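**Strategy.** The 1,2-dioxane (O1–O2–C3–C4–C5–C6) is disconnected at O2–C3. C3 holds a peroxide oxygen and lies β to the ester carbonyl, so the O2–C3 bond plus the acetate arm can be read as a β-lactone opened by SN2 attack at its ring CH–O carbon. The precursor is an (R)-4-substituted oxetan-2-one whose side chain ends, two methylenes on, in a methoxy hydroperoxy ketal bearing the pentynyl group. One equivalent of base lets the peroxide anion displace the lactone carboxylate: the dioxane closes, C3 inverts to (S) and the acetic acid arm is released in one operation. Acidic methanol then funnels C6 to the anomeric epimer, and the enyne chain is attached last by Sonogashira coupling.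

Key step: step 8

Remark (assumption): the sense of induction of the aluminium triamine cyclocondensation catalyst is taken from its behaviour with unbranched aliphatic aldehydes, so the D-valinol-derived (R,R)-ligand is specified for the (R)-lactone; if a first run shows the opposite sense, the antipodal ligand is used.

**Step 1**
Reactants: 1 hept-6-yn-1-ol
Product: 2 hept-6-ynal
Conditions: TEMPO (10 mol%), PhI(OAc)2 (1.1 equiv), CH2Cl2, rt
Reagents that add atoms: none
Why: Oxoammonium-mediated alcohol oxidation (TEMPO/PhI(OAc)2) should stop at the aldehyde and leave the terminal alkyne untouched.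

**Step 2**
Reactants: 2 hept-6-ynal
Product: 3 2-methylidenehept-6-ynal
Conditions: 37% aq. CH2O (1.1 equiv), pyrrolidine (10 mol%), EtCO2H (10 mol%), i-PrOH, 45 °C
Reagents that add atoms: formaldehyde, C=O
Why: Amine-catalysed Mannich condensation followed by loss of the amine (organocatalytic α-methylenation) is dependable for unbranched aldehydes, and the enal is carried on at once to avoid dimerisation.

**Step 3**
Reactants: 3 2-methylidenehept-6-ynal
Product: 4 2-methylidenehept-6-yn-1-ol
Conditions: NaBH4, CeCl3·7H2O, MeOH, 0 °C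
Reagents that add atoms: none
Why: Luche reduction delivers hydride to the carbonyl carbon only, so the allylic alcohol should form without conjugate reduction.

**Step 4**
Reactants: 4 2-methylidenehept-6-yn-1-ol; 5 triethyl orthoacetate
Product: 7 ethyl 4-methylidenenon-8-ynoate, via ketene acetal 6 (not isolated)
Conditions: MeC(OEt)3 (6 equiv), EtCO2H (cat.), 140 °C, EtOH distilled off
Reagents that add atoms: none
Why: Johnson–Claisen rearrangement, in which the mixed ketene acetal of the 2-substituted allylic alcohol undergoes a [3,3]-sigmatropic shift that adds the two-carbon ester arm and regenerates a 1,1-disubstituted alkene.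

**Step 5**
Reactants: 7 ethyl 4-methylidenenon-8-ynoate
Product: 8 4-methylidenenon-8-ynal
Conditions: i-Bu2AlH (1.05 equiv), CH2Cl2, −78 °C; MeOH, then aq. potassium sodium tartrate
Reagents that add atoms: none
Why: Partial ester reduction works because the aluminium hemiacetal persists at −78 °C and releases the aldehyde only on work-up, while the alkyne and alkene are inert at this temperature.

**Step 6**
Reactants: 8 4-methylidenenon-8-ynal; 9 acetyl bromide
Product: 10 (4R)-4-(3-methylideneoct-7-ynyl)oxetan-2-one
Conditions: AcBr (1.9 equiv), i-Pr2NEt (1.7 equiv), AlMe3 (10 mol%) + (R,R)-BnN[CH2CH(i-Pr)NHSO2CF3]2 (10 mol%), CH2Cl2, −50 °C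
Reagents that add atoms: none
Why: Catalytic asymmetric acyl halide–aldehyde cyclocondensation (ketene–aldehyde [2+2]), in which ketene made in the flask adds to the aldehyde bound to the chiral aluminium triamine complex; the ligand shields one carbonyl face and so should set the lactone carbon as (R).

**Step 7**
Reactants: 10 (4R)-4-(3-methylideneoct-7-ynyl)oxetan-2-one
Product: 12 (4R)-4-(3-hydroperoxy-3-methoxyoct-7-ynyl)oxetan-2-one (both epimers at the ketal carbon), via carbonyl oxide 11 (not isolated)
Conditions: O3/O2, MeOH–CH2Cl2 (1:4), Sudan Red 7B (trace), −78 °C, stopped when the dye fades; N2 purge, no reductant, concentrated below 20 °C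
Reagents that add atoms: ozone, [O-][O+]=O; methanol, CO
Why: Ozonolysis with solvent trapping, in which the 1,1-disubstituted alkene reacts much faster than the terminal alkyne, its primary ozonide splits into formaldehyde and the more substituted carbonyl oxide, and methanol captures that carbonyl oxide as the methoxy hydroperoxy ketal while the cold neutral medium leaves the β-lactone closed.

**Step 8**
Reactants: 12 (4R)-4-(3-hydroperoxy-3-methoxyoct-7-ynyl)oxetan-2-one
Product: 14 2-[(3S)-6-methoxy-6-(pent-4-ynyl)-1,2-dioxan-3-yl]acetic acid (both C6 epimers), via cesium carboxylate 13 (not isolated)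
Conditions: Cs2CO3 (1.0 equiv), dry DMF (0.01 M), 0 °C to rt; then cold 0.5 M HCl to pH 3, EtOAc extraction
Reagents that add atoms: none
Why: Proposed new method: Cs2CO3 ionises only the hydroperoxide, which is far more acidic than the lactone α-CH2, and the resulting α-effect peroxide anion attacks the lactone CH–O carbon from the side opposite the ring oxygen, expelling the strained-ring carboxylate (SN2 with alkyl–oxygen cleavage). The closest known reaction types are the base-mediated ring closure of hydroperoxy ketals onto secondary sulfonates or halides to give 1,2-dioxanes and 1,2-dioxolanes, and the inversion-selective alkyl–oxygen opening of 4-substituted β-lactones by soft nucleophiles such as azide, thiolates, carboxylates and cuprates. The 1,2-dioxane closes in a 6-exo-tet mode through a chair-like transition state, the O2–C3 bond forming as the oxetanone C4–O1 bond breaks. C3 is controlled by the substrate alone, since clean inversion turns the (R)-lactone carbon into (3S), while C6 stays a mixture to be corrected in step 9. The step needs attack at the alkyl rather than the acyl carbon and no E1cB opening to the enoate: the two-methylene tether secures the first (six-membered closure against an eight-membered perester), the acidity gap and the weak carbonate base secure the second, and high dilution holds back intermolecular oligomerisation. Because the ring-opened product is a carboxylate salt, α-deprotonation and hence β-elimination of the peroxide are shut off, which protects the inverted centre until the acidic quench.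

**Step 9**
Reactants: 14 2-[(3S)-6-methoxy-6-(pent-4-ynyl)-1,2-dioxan-3-yl]acetic acid
Product: 16 methyl 2-[(3S,6R)-6-methoxy-6-(pent-4-ynyl)-1,2-dioxan-3-yl]acetate, via ester epimer mixture 15 (not isolated)
Conditions: Me3SiCHN2 (1.2 equiv), MeOH–PhMe (1:3), 0 °C; AcOH quench; then camphorsulfonic acid (10 mol%), MeOH, rt; solid NaHCO3
Reagents that add atoms: trimethylsilyldiazomethane, C[Si](C)(C)C=[N+]=[N-]; methanol, CO (exchanges the ketal methoxy group)
Why: Neutral esterification by diazomethane generated from Me3SiCHN2 and methanol is followed by acid-catalysed acetal anomerisation through a cyclic peroxycarbenium ion, which should converge on the (6R) epimer with methoxy axial (anomeric effect) and both carbon substituents equatorial, that is methoxy cis to the CH2CO2Me arm.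

**Step 10**
Reactants: 17 dec-9-yn-1-ol
Product: 19 10-(trimethylsilyl)dec-9-yn-1-ol, via bis-silyl ether 18 (not isolated)
Conditions: n-BuLi (2.2 equiv), THF, −78 to 0 °C; Me3SiCl (2.4 equiv), −78 °C to rt; 1 M HCl, rt
Reagents that add atoms: chlorotrimethylsilane, C[Si](C)(C)Cl
Why: C-silylation of a terminal alkyne through its alkoxide–acetylide dianion silylates both sites, and dilute acid then cleaves only the labile O–Si bond.

**Step 11**
Reactants: 19 10-(trimethylsilyl)dec-9-yn-1-ol
Product: 20 10-(trimethylsilyl)dec-9-ynal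
Conditions: TEMPO (10 mol%), PhI(OAc)2 (1.1 equiv), CH2Cl2, rt
Reagents that add atoms: none
Why: The same oxoammonium-mediated alcohol oxidation as in step 1 is mild enough to leave the alkynylsilane intact.

**Step 12**
Reactants: 20 10-(trimethylsilyl)dec-9-ynal
Product: 21 (E)-1-iodo-11-(trimethylsilyl)undec-1-en-10-yne
Conditions: CHI3 (2 equiv), CrCl2 (6 equiv), dioxane–THF (6:1), 0 °C to rt, dark
Reagents that add atoms: iodoform, IC(I)I
Why: Takai iodo-olefination, in which the geminal dichromium species from iodoform adds to the aldehyde and eliminates to the E-vinyl iodide; the dioxane co-solvent is chosen to favour E and the alkynylsilane is inert to divalent chromium.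

**Step 13**
Reactants: 16 methyl 2-[(3S,6R)-6-methoxy-6-(pent-4-ynyl)-1,2-dioxan-3-yl]acetate; 21 (E)-1-iodo-11-(trimethylsilyl)undec-1-en-10-yne
Product: 22 methyl 2-[(3S,6R)-6-methoxy-6-[(6E)-16-(trimethylsilyl)hexadec-6-ene-4,15-diynyl]-1,2-dioxan-3-yl]acetate
Conditions: PdCl2(PPh3)2 (5 mol%), CuI (10 mol%), Et3N (3 equiv), THF, degassed, rt
Reagents that add atoms: none
Why: Sonogashira coupling (oxidative addition of the vinyl iodide to zerovalent palladium, transfer of the copper acetylide of 16, reductive elimination) retains the E geometry, and at room temperature with little free phosphine the 1,2-dioxane and the silyl-capped alkyne should survive.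

**Step 14**
Reactants: 22 methyl 2-[(3S,6R)-6-methoxy-6-[(6E)-16-(trimethylsilyl)hexadec-6-ene-4,15-diynyl]-1,2-dioxan-3-yl]acetate
Product: 23 methyl 2-[(3S,6R)-6-[(6E)-hexadec-6-ene-4,15-diynyl]-6-methoxy-1,2-dioxan-3-yl]acetate (CNP0314169.1)
Conditions: Bu4NF (1.5 equiv), AcOH (1.5 equiv), THF, 0 °C to rt
Reagents that add atoms: none
Why: Fluoride-induced protodesilylation of the alkynylsilane, with the acetic acid buffer keeping the medium non-basic so that the β-peroxy ester cannot open by E1cB elimination.

**Compound list**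
1 | hept-6-yn-1-ol | C#CCCCCCO | starting material
2 | hept-6-ynal | C#CCCCCC=O | intermediate
3 | 2-methylidenehept-6-ynal | C#CCCCC(=C)C=O | intermediate
4 | 2-methylidenehept-6-yn-1-ol | C#CCCCC(=C)CO | intermediate
5 | triethyl orthoacetate | CC(OCC)(OCC)OCC | starting material
6 | 1-ethoxy-1-(2-methylidenehept-6-ynyloxy)ethene (mixed ketene acetal) | C=C(OCC)OCC(=C)CCCC#C | intermediate
7 | ethyl 4-methylidenenon-8-ynoate | CCOC(=O)CCC(=C)CCCC#C | intermediate
8 | 4-methylidenenon-8-ynal | O=CCCC(=C)CCCC#C | intermediate
9 | acetyl bromide | CC(Br)=O | starting material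
10 | (4R)-4-(3-methylideneoct-7-ynyl)oxetan-2-one | O=C1C[C@@H](CCC(=C)CCCC#C)O1 | intermediate
11 | carbonyl oxide of (4R)-4-(3-oxooct-7-ynyl)oxetan-2-one | O=C1C[C@@H](CCC(=[O+][O-])CCCC#C)O1 | intermediate
12 | (4R)-4-(3-hydroperoxy-3-methoxyoct-7-ynyl)oxetan-2-one, both ketal epimers | O=C1C[C@@H](CCC(OC)(OO)CCCC#C)O1 | intermediate
13 | cesium 2-[(3S)-6-methoxy-6-(pent-4-ynyl)-1,2-dioxan-3-yl]acetate, both C6 epimers | [Cs+].[O-]C(=O)C[C@@H]1CCC(OC)(CCCC#C)OO1 | intermediate
14 | 2-[(3S)-6-methoxy-6-(pent-4-ynyl)-1,2-dioxan-3-yl]acetic acid, both C6 epimers | OC(=O)C[C@@H]1CCC(OC)(CCCC#C)OO1 | intermediate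
15 | methyl 2-[(3S)-6-methoxy-6-(pent-4-ynyl)-1,2-dioxan-3-yl]acetate, both C6 epimers | COC(=O)C[C@@H]1CCC(OC)(CCCC#C)OO1 | intermediate
16 | methyl 2-[(3S,6R)-6-methoxy-6-(pent-4-ynyl)-1,2-dioxan-3-yl]acetate | C#CCCC[C@]1(OC)CC[C@@H](CC(=O)OC)OO1 | intermediate
17 | dec-9-yn-1-ol | C#CCCCCCCCCO | starting material
18 | trimethyl[10-(trimethylsilyloxy)dec-1-ynyl]silane | C[Si](C)(C)C#CCCCCCCCCO[Si](C)(C)C | intermediate
19 | 10-(trimethylsilyl)dec-9-yn-1-ol | C[Si](C)(C)C#CCCCCCCCCO | intermediate
20 | 10-(trimethylsilyl)dec-9-ynal | C[Si](C)(C)C#CCCCCCCCC=O | intermediate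
21 | (E)-1-iodo-11-(trimethylsilyl)undec-1-en-10-yne | C[Si](C)(C)C#CCCCCCCC/C=C/I | intermediate
22 | methyl 2-[(3S,6R)-6-methoxy-6-[(6E)-16-(trimethylsilyl)hexadec-6-ene-4,15-diynyl]-1,2-dioxan-3-yl]acetate | C[Si](C)(C)C#CCCCCCCC/C=C/C#CCCC[C@]1(OC)CC[C@@H](CC(=O)OC)OO1 | intermediate
23 | methyl 2-[(3S,6R)-6-[(6E)-hexadec-6-ene-4,15-diynyl]-6-methoxy-1,2-dioxan-3-yl]acetate (CNP0314169.1) | C#CCCCCCCC/C=C/C#CCCC[C@]1(OC)CC[C@@H](CC(=O)OC)OO1 | target

**Step count.** Total: 14 steps. Longest linear sequence: 11 steps (steps 1–9, 13 and 14, from hept-6-yn-1-ol).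

**Steps most likely to fail**

Step 8 (new method). The peroxide anion may prove too weak a nucleophile toward the secondary lactone carbon, so that intermolecular acyl attack or carboxylate-driven oligomerisation outruns the 6-exo-tet closure. The fallback uses the known ring closure of a hydroperoxy ketal onto a secondary mesylate. It sets out from 10:
- LiBH4 in THF reduces the lactone to (3R)-6-methylideneundec-10-yne-1,3-diol F1.
- Selective primary silylation (t-BuMe2SiCl, imidazole, 0 °C) gives (3R)-1-(tert-butyldimethylsilyloxy)-6-methylideneundec-10-yn-3-ol F2.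
- MsCl/Et3N gives (3R)-1-(tert-butyldimethylsilyloxy)-6-methylideneundec-10-yn-3-yl methanesulfonate F3.
- Dye-limited ozonolysis in MeOH–CH2Cl2, as in step 7, gives (3R)-1-(tert-butyldimethylsilyloxy)-6-hydroperoxy-6-methoxyundec-10-yn-3-yl methanesulfonate F4.
- KOt-Bu/18-crown-6 in THF closes the ring with inversion to tert-butyl{2-[(3S)-6-methoxy-6-(pent-4-ynyl)-1,2-dioxan-3-yl]ethoxy}dimethylsilane F5.
- Buffered fluoride frees 2-[(3S)-6-methoxy-6-(pent-4-ynyl)-1,2-dioxan-3-yl]ethanol F6.
- TEMPO/PhI(OAc)2 in aqueous MeCN oxidises F6 to the acid, and the route is rejoined at 14.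

Step 7. Ozone may over-oxidise the terminal alkyne before the alkene is consumed, or the lactone may be opened by methanol while the peroxide is handled. The fallback avoids ozone and sets out from 10:
- OsO4 (cat.)/N-methylmorpholine N-oxide dihydroxylates only the alkene, giving (4R)-4-[3-hydroxy-3-(hydroxymethyl)oct-7-ynyl]oxetan-2-one F7.
- NaIO4 cleaves the diol to (4R)-4-(3-oxooct-7-ynyl)oxetan-2-one F8.
- HC(OMe)3/MeOH with pyridinium tosylate gives (4R)-4-(3,3-dimethoxyoct-7-ynyl)oxetan-2-one F9.
- Acid-catalysed exchange of one methoxy group with anhydrous ethereal H2O2 (camphorsulfonic acid, 0 °C) gives the hydroperoxy ketal, and the route is rejoined at 12.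

Step 6. An unselective background cycloaddition may erode the enantioselectivity, or the aluminium Lewis acid may trigger a carbonyl–ene cyclisation onto the 1,1-disubstituted alkene. The fallback sets the carbinol centre by biocatalytic ketone reduction and sets out from 8:
- Roskamp homologation (ethyl diazoacetate, SnCl2 cat., CH2Cl2) gives ethyl 6-methylidene-3-oxoundec-10-ynoate F10.
- An (R)-selective ketoreductase with cofactor recycling reduces it to ethyl (3R)-3-hydroxy-6-methylideneundec-10-ynoate F11.
- LiOH gives (3R)-3-hydroxy-6-methylideneundec-10-ynoic acid F12.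
- Carboxyl activation (PhSO2Cl, pyridine, 0 °C) closes the β-lactone with retention, and the route is rejoined at 10.

**Further compounds**
F1 | step 8 | (3R)-6-methylideneundec-10-yne-1,3-diol | OCC[C@@H](CCC(=C)CCCC#C)O
F2 | step 8 | (3R)-1-(tert-butyldimethylsilyloxy)-6-methylideneundec-10-yn-3-ol | CC(C)(C)[Si](C)(C)OCC[C@@H](CCC(=C)CCCC#C)O
F3 | step 8 | (3R)-1-(tert-butyldimethylsilyloxy)-6-methylideneundec-10-yn-3-yl methanesulfonate | CC(C)(C)[Si](C)(C)OCC[C@@H](CCC(=C)CCCC#C)OS(C)(=O)=O
F4 | step 8 | (3R)-1-(tert-butyldimethylsilyloxy)-6-hydroperoxy-6-methoxyundec-10-yn-3-yl methanesulfonate, both C6 epimers | CC(C)(C)[Si](C)(C)OCC[C@@H](CCC(OC)(OO)CCCC#C)OS(C)(=O)=O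
F5 | step 8 | tert-butyl{2-[(3S)-6-methoxy-6-(pent-4-ynyl)-1,2-dioxan-3-yl]ethoxy}dimethylsilane, both C6 epimers | CC(C)(C)[Si](C)(C)OCC[C@@H]1CCC(OC)(CCCC#C)OO1
F6 | step 8 | 2-[(3S)-6-methoxy-6-(pent-4-ynyl)-1,2-dioxan-3-yl]ethanol, both C6 epimers | OCC[C@@H]1CCC(OC)(CCCC#C)OO1
F7 | step 7 | (4R)-4-[3-hydroxy-3-(hydroxymethyl)oct-7-ynyl]oxetan-2-one, both carbinol epimers | O=C1C[C@@H](CCC(O)(CO)CCCC#C)O1
F8 | step 7 | (4R)-4-(3-oxooct-7-ynyl)oxetan-2-one | O=C1C[C@@H](CCC(=O)CCCC#C)O1
F9 | step 7 | (4R)-4-(3,3-dimethoxyoct-7-ynyl)oxetan-2-one | O=C1C[C@@H](CCC(OC)(OC)CCCC#C)O1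
F10 | step 6 | ethyl 6-methylidene-3-oxoundec-10-ynoate | CCOC(=O)CC(=O)CCC(=C)CCCC#C
F11 | step 6 | ethyl (3R)-3-hydroxy-6-methylideneundec-10-ynoate | CCOC(=O)C[C@@H](CCC(=C)CCCC#C)O
F12 | step 6 | (3R)-3-hydroxy-6-methylideneundec-10-ynoic acid | OC(=O)C[C@@H](CCC(=C)CCCC#C)O
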